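(Readings and results are simulated with constants of no real substance, and the scatter is random.)

The starting material left in the delta run at 20.0 h lies 3.6 percentage points below the epsilon run, and at 30.0 h it lies 1.7 points below, with a scatter of 1 point on each reading. Those two runs differ in their protic impurity, so I suppose that each impurity molecule removes one molecule of starting material.

| setting | epsilon | delta | birch | oak | ash | elm |
|---|---|---|---|---|---|---|
| starting material | 0.82 M | 0.82 M | 0.82 M | 0.82 M | 0.82 M | 0.82 M |
| reagent | 0.902 M (in portions, 3) | 0.902 M (in portions, 3) | 0.902 M (in portions, 3) | 0.902 M (in portions, 3) | 0.902 M (in portions, 3) | 0.902 M (in portions, 3) |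
| capture agent | 0.041 M | 0.041 M | 0.0410 M | 0.0410 M | 0.0410 M | 0.0410 M |
| protic impurity | 0.0045 M | 0.033 M | 0.00400 M | 0.00800 M | 0.0150 M | 0.0300 M |
| remark | run made earlier; portions every 12 h | run made earlier; portions every 12 h | the portions of reagent follow each other after 12 h, the first at the start | the portions of reagent follow each other after 12 h, the first at the start | the portions of reagent follow each other after 12 h, the first at the start | the portions of reagent follow each other after 12 h, the first at the start |
| time |  |  | 40 h | 40 h | 40 h | 40 h |

| run | time / h | product / % | starting material / % |
|---|---|---|---|
| epsilon | 4.00 | 1.3 | 78.8 |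
| epsilon | 10.0 | 5.2 | 69.7 |
| epsilon | 20.0 | 15.6 | 42.8 |
| epsilon | 30.0 | 28.6 | 23.6 |
| delta | 8.00 | 3.7 | 68.8 |
| delta | 15.0 | 9.9 | 51.4 |
| delta | 20.0 | 16.5 | 39.2 |
| delta | 30.0 | 27.0 | 21.9 |

(each reading ± 1 percentage point)

- the analysis behind the earlier runs scatters by 1 percentage point, standard deviation
- "hardly changes" means that all values lie within two and a half points (for a concentration: within two and a half percent of the largest)

- amount of product at the end, in percent of the starting material charged for birch, oak, ash, elm, in this order
- the shape of the row from first to last (rises all the way / hardly changes / falls all the way / rises, then falls / falls, then rises)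

I fold this into one number. The quench share is the protic impurity charged divided by the starting material charged, the part of the starting material that the impurity can remove; in elm it is 3.66%, and in birch 0.488%. Between delta and epsilon the shares differ by 3.48%, which is the size of the gaps just read, given their scatter.

Now I join the two ends of the row. Starting material lost to the impurity costs product in proportion to the part of it that reaches product by the end. Carrying the last slope of the epsilon run forward in a straight line gives about 41.6% at 40 h. So elm should end about 1.3 points behind birch, inside the margin for a flat row. One number is enough for the shape, but the level had to come from the slope.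

The forecast gives 42.5%, 42.5%, 42.3% and 42%, so hardly changes, on grounds of its own: “so the row should stay flat”.

The flasks give 38.8%, 38.7%, 38.5% and 38.1%, so hardly changes, and elm ends 0.7 points behind birch, less than my 1.3 points.

    starting material + reagent → open intermediate (k = 0.268 L mol⁻¹ h⁻¹)
    starting material + protic impurity → quenched substrate (k = 2.64 L mol⁻¹ h⁻¹)
    open intermediate + capture agent → trapped intermediate (k = 0.0473 L mol⁻¹ h⁻¹)
    open intermediate ⇌ product (K = 2.78, k = 0.0326 h⁻¹)

Elm holds 3.66% quenched substrate at 40.0 h, as its quench share of 3.66% says, and ash holds 1.83% against a share of 1.83%. The path from starting material and protic impurity to quenched substrate is not the reason for elm's level: without it, elm's product moves from 38.1% to just 38.9%. A part of elm's level comes from the slow addition of reagent together with the time given: in elm, reagent in one portion gives 49.5%, and ten times the time gives 67.2%. In that longer run, birch stands 2.3 points above elm at 400 h.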